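**Retrosynthetic overview**
1. Last and decisive disconnection: the pyranone O1–C2 bond (ring C). It is made by cyclodehydration of 1,3-diketone 6 through the hydroxyl next to the benzyl group, steered to the 8-benzyl isomer by a boronic acid clipped onto the side-chain catechol.
2. C2–C3: diketone 6 from acetophenone 4 and benzoyl chloride 5 (Claisen-type C-acylation; ring B enters here).
3. C8–CH2: 4 from phloroacetophenone 1 and 2,3-dihydroxybenzyl alcohol 2 (ortho-quinone methide benzylation; C3 and C5 of 1 are equivalent, so no regiochemical question arises).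
4. Ring order: ring A, ring B and the catechol ring are bought; ring C is the only ring formed, in the final step. No protecting groups.

Assumption: the target has no stereocentre (achiral flavone with a CH2 linker), so "single enantiomer" sets no stereochemical task.
Assumption: salts and conjugate bases of a numbered compound (for example a lithium enolate) are treated as forms of that compound, not as separate compounds.

**Route**

Step 1
Reactants: 1 2',4',6'-trihydroxyacetophenone (phloroacetophenone), 2 2,3-dihydroxybenzyl alcohol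
Product: 4 1-[3-(2,3-dihydroxybenzyl)-2,4,6-trihydroxyphenyl]ethan-1-one, via ortho-quinone methide 3 (not isolated)
Conditions: 1 (2.5 equiv), TsOH·H2O (10 mol %), 1,4-dioxane, 60 °C, 2 (1.0 equiv) added over 4 h; excess 1 recovered
Reagents that add atoms: none
Why: Acid-catalysed dehydration of 2 gives ortho-quinone methide 3, which is trapped by the nucleophilic ring carbon of 1 in a Friedel–Crafts-type conjugate addition (ortho-quinone methide C-benzylation); C3 and C5 of 1 are equivalent, so only one mono-benzyl product can form, and the acyl group plus excess 1 suppress double benzylation.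

Step 2
Reactants: 4 1-[3-(2,3-dihydroxybenzyl)-2,4,6-trihydroxyphenyl]ethan-1-one, 5 benzoyl chloride
Product: 6 1-[3-(2,3-dihydroxybenzyl)-2,4,6-trihydroxyphenyl]-3-phenylpropane-1,3-dione
Conditions: LiN(SiMe3)2 (7.0 equiv), degassed THF, −78 → −10 °C; then 5 (1.05 equiv), −78 → 23 °C; then 1 M HCl aq, 0 °C
Reagents that add atoms: none
Why: Claisen-type C-acylation of the ketone enolate inside the lithium polyanion of 4 (the protecting-group-free Baker–Venkataraman variant used for 5,7-dihydroxyflavones); the enolate carbon is the most nucleophilic site at −78 °C, so one equivalent of acid chloride gives the 1,3-diketone rather than aryl esters, and cold dilute acid does not dehydrate it.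

Step 3
Reactants: 6 1-[3-(2,3-dihydroxybenzyl)-2,4,6-trihydroxyphenyl]-3-phenylpropane-1,3-dione
Product: 10 8-(2,3-dihydroxybenzyl)-5,7-dihydroxy-2-phenyl-4H-chromen-4-one, via diketone arylboronate 7 (not isolated), via hemiketal arylboronate 8 (not isolated), via flavone arylboronate 9 (not isolated)
Conditions: 3,5-(CF3)2C6H3B(OH)2 (1.05 equiv), 4 Å molecular sieves, MeNO2 (0.02 M), 23 → 45 °C; then MeOH/1 M HCl aq, 23 °C
Reagents that add atoms: none
Why: Proposed new method: a substrate-anchored boron Lewis acid steers the C–O ring closure — the electron-poor arylboronic acid condenses only with the catechol (the sole 1,2-diol) to give three-coordinate dioxaborole 7, whose single vacant site cannot chelate the diketone but lies within reach of the oxygens on the benzyl side only, so it activates the benzoyl carbonyl for attack by the neighbouring 2'-OH and then abstracts the C2 hydroxyl of hemiketal 8 (the resulting hydroxyborate removes H3), while the isomeric hemiketal closed through the remote 6'-OH cannot reach boron and reverts by fast ring–chain tautomerism (Curtin–Hammett funnel), giving 9 and, after hydrolysis of the boronate, 10; the closest known chemistry is acid-catalysed cyclodehydration of 2-hydroxyaryl 1,3-diketones (Baker–Venkataraman endgame) combined with arylboronic acid catalysis of hydroxyl ionisation and covalent template (scaffolding) catalysis.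

**Compound list**
1 | 2',4',6'-trihydroxyacetophenone (phloroacetophenone) | CC(=O)c1c(O)cc(O)cc1O | starting material
2 | 2,3-dihydroxybenzyl alcohol | OCc1cccc(O)c1O | starting material
3 | 2-hydroxy-6-methylidenecyclohexa-2,4-dien-1-one (ortho-quinone methide of 2; not isolated) | C=C1C=CC=C(O)C1=O | intermediate
4 | 1-[3-(2,3-dihydroxybenzyl)-2,4,6-trihydroxyphenyl]ethan-1-one | CC(=O)c1c(O)cc(O)c(Cc2cccc(O)c2O)c1O | intermediate
5 | benzoyl chloride | O=C(Cl)c1ccccc1 | starting material
6 | 1-[3-(2,3-dihydroxybenzyl)-2,4,6-trihydroxyphenyl]-3-phenylpropane-1,3-dione | O=C(CC(=O)c1ccccc1)c1c(O)cc(O)c(Cc2cccc(O)c2O)c1O | intermediate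
7 | 1-{3-[(2-[3,5-bis(trifluoromethyl)phenyl]-1,3,2-benzodioxaborol-4-yl)methyl]-2,4,6-trihydroxyphenyl}-3-phenylpropane-1,3-dione (not isolated) | O=C(CC(=O)c1ccccc1)c1c(O)cc(O)c(Cc2cccc3OB(c4cc(C(F)(F)F)cc(C(F)(F)F)c4)Oc23)c1O | intermediate
8 | 8-({2-[3,5-bis(trifluoromethyl)phenyl]-1,3,2-benzodioxaborol-4-yl}methyl)-2,5,7-trihydroxy-2-phenyl-2,3-dihydro-4H-chromen-4-one (racemic hemiketal; its stereocentre is lost on dehydration; not isolated) | O=C1CC(O)(c2ccccc2)Oc2c(Cc3cccc4OB(c5cc(C(F)(F)F)cc(C(F)(F)F)c5)Oc34)c(O)cc(O)c12 | intermediate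
9 | 8-({2-[3,5-bis(trifluoromethyl)phenyl]-1,3,2-benzodioxaborol-4-yl}methyl)-5,7-dihydroxy-2-phenyl-4H-chromen-4-one (not isolated) | O=c1cc(-c2ccccc2)oc2c(Cc3cccc4OB(c5cc(C(F)(F)F)cc(C(F)(F)F)c5)Oc34)c(O)cc(O)c12 | intermediate
10 | 8-(2,3-dihydroxybenzyl)-5,7-dihydroxy-2-phenyl-4H-chromen-4-one (CNP0031733.0) | O=c1cc(-c2ccccc2)oc2c(Cc3cccc(O)c3O)c(O)cc(O)c12 | target

**Totals and risks**

Total step count: 3. Longest linear sequence: 3.

The three steps most likely to fail, most risky first:

Step 3 (the proposed templated cyclodehydration). The risk is incomplete regiocontrol, giving the 6-benzyl isomer by an untemplated acid pathway, or a boron resting state on a flanking phenol that slows turnover. The isomer ratio can be read from the crude 1H NMR and HMBC (chelated 5-OH to the protonated C6). The fallback uses known chemistry, sets out from 4 and comes back at 10, and fixes the ring oxygen by protection instead of by the template. MOMCl (4.5 equiv) and iPr2NEt in CH2Cl2 at 0 → 23 °C cap the four unchelated hydroxyls and leave the hindered, carbonyl-chelated hydroxyl next to the benzyl group free, giving 1-[2-hydroxy-4,6-bis(methoxymethoxy)-3-{[2,3-bis(methoxymethoxy)phenyl]methyl}phenyl]ethan-1-one F1; a minor isomer with the other ortho hydroxyl free is removed on silica. Claisen–Schmidt condensation with benzaldehyde (KOH, EtOH, 23 °C) gives (E)-1-[2-hydroxy-4,6-bis(methoxymethoxy)-3-{[2,3-bis(methoxymethoxy)phenyl]methyl}phenyl]-3-phenylprop-2-en-1-one F2. I2 (10 mol %) in DMSO at 120 °C closes the only free ortho hydroxyl onto the enone and dehydrogenates to 8-{[2,3-bis(methoxymethoxy)phenyl]methyl}-5,7-bis(methoxymethoxy)-2-phenyl-4H-chromen-4-one F3 (partial MOM loss here is harmless). 3 M HCl in MeOH at 50 °C then removes the MOM groups to give 10.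

Step 2 (polyanion acylation). The risk is poor solubility of the lithium polyanion of a pentaphenol and competing O-benzoylation. The fallback sets out from 4 and comes back at 6, masking four phenols so that a soluble phenoxide–enolate dianion is acylated. TBSCl (4.4 equiv) and imidazole in DMF at 23 °C give 1-[2-hydroxy-4,6-bis(tert-butyldimethylsilyloxy)-3-{[2,3-bis(tert-butyldimethylsilyloxy)phenyl]methyl}phenyl]ethan-1-one F4; any isomer with the other ortho hydroxyl free converges on the same diketone later. LiN(SiMe3)2 (3.2 equiv) in THF at −78 °C followed by 5 gives 1-[2-hydroxy-4,6-bis(tert-butyldimethylsilyloxy)-3-{[2,3-bis(tert-butyldimethylsilyloxy)phenyl]methyl}phenyl]-3-phenylpropane-1,3-dione F5. Bu4NF (4.4 equiv) buffered with AcOH in THF at 0 °C removes the silyl groups without cyclisation and returns 6.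

Step 1 (benzylation). The risk is double benzylation, self-condensation of 3 with the catechol ring of 2, or sluggish attack by the acyl-deactivated ring of 1. The fallback sets out from 2 and comes back at 4, reversing the order of the two C–C bond formations so that the far more nucleophilic parent phenol captures 3. Compound 2 is added slowly to phloroglucinol (5 equiv, commercial) with TsOH·H2O (5 mol %) in 1,4-dioxane at 40 °C to give 2-(2,3-dihydroxybenzyl)benzene-1,3,5-triol F6; the excess phloroglucinol is washed out with water. Hoesch acylation (MeCN, ZnCl2, HCl gas, Et2O, 0 °C) at either of the two equivalent free ring positions gives 1-[3-(2,3-dihydroxybenzyl)-2,4,6-trihydroxyphenyl]ethan-1-iminium chloride F7, which is hydrolysed in water at 100 °C to 4.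

**Further compounds**
F1 | step 3 | 1-[2-hydroxy-4,6-bis(methoxymethoxy)-3-{[2,3-bis(methoxymethoxy)phenyl]methyl}phenyl]ethan-1-one | CC(=O)c1c(OCOC)cc(OCOC)c(Cc2cccc(OCOC)c2OCOC)c1O
F2 | step 3 | (E)-1-[2-hydroxy-4,6-bis(methoxymethoxy)-3-{[2,3-bis(methoxymethoxy)phenyl]methyl}phenyl]-3-phenylprop-2-en-1-one | O=C(/C=C/c1ccccc1)c1c(OCOC)cc(OCOC)c(Cc2cccc(OCOC)c2OCOC)c1O
F3 | step 3 | 8-{[2,3-bis(methoxymethoxy)phenyl]methyl}-5,7-bis(methoxymethoxy)-2-phenyl-4H-chromen-4-one | O=c1cc(-c2ccccc2)oc2c(Cc3cccc(OCOC)c3OCOC)c(OCOC)cc(OCOC)c12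
F4 | step 2 | 1-[2-hydroxy-4,6-bis(tert-butyldimethylsilyloxy)-3-{[2,3-bis(tert-butyldimethylsilyloxy)phenyl]methyl}phenyl]ethan-1-one | CC(=O)c1c(O[Si](C)(C)C(C)(C)C)cc(O[Si](C)(C)C(C)(C)C)c(Cc2cccc(O[Si](C)(C)C(C)(C)C)c2O[Si](C)(C)C(C)(C)C)c1O
F5 | step 2 | 1-[2-hydroxy-4,6-bis(tert-butyldimethylsilyloxy)-3-{[2,3-bis(tert-butyldimethylsilyloxy)phenyl]methyl}phenyl]-3-phenylpropane-1,3-dione | O=C(CC(=O)c1ccccc1)c1c(O[Si](C)(C)C(C)(C)C)cc(O[Si](C)(C)C(C)(C)C)c(Cc2cccc(O[Si](C)(C)C(C)(C)C)c2O[Si](C)(C)C(C)(C)C)c1O
F6 | step 1 | 2-(2,3-dihydroxybenzyl)benzene-1,3,5-triol | Oc1cc(O)c(Cc2cccc(O)c2O)c(O)c1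
F7 | step 1 | 1-[3-(2,3-dihydroxybenzyl)-2,4,6-trihydroxyphenyl]ethan-1-iminium chloride | CC(=[NH2+])c1c(O)cc(O)c(Cc2cccc(O)c2O)c1O.[Cl-]
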